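The readings are calculated from invented constants; the scatter is artificial.

The easy step comes first: I multiply each percentage by the substrate charged and replace each flat curve by its mean.

| flask | substrate | capture agent | solid reagent | remark | time |
|---|---|---|---|---|---|
| alpha | 0.013 M (in portions, 2) | 6 mM | 10 mM | run made earlier; portions every 1.0 min |  |
| gamma | 0.030 M (in portions, 2) | 6 mM | 10 mM | run made earlier; portions every 1.0 min |  |
| flask | 0.020 M (in portions, 2) | 6.00 mM | 10.0 mM | the portions of substrate follow each other after 1.0 min, the first at the start | 6.0 d |

| run | time / d | target / % | side product / % |
|---|---|---|---|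
| alpha | 0.833 | 31.2 | 32.9 |
| alpha | 1.67 | 30.8 | 33.7 |
| alpha | 2.50 | 32.5 | 32.1 |
| alpha | 3.00 | 31.9 | 32.3 |
| alpha | 4.00 | 30.5 | 32.9 |
| alpha | 5.00 | 32.7 | 31.4 |
| gamma | 0.417 | 14.3 | 15.8 |
| gamma | 0.625 | 16.0 | 13.2 |
| gamma | 1.04 | 13.7 | 14.9 |
| gamma | 1.67 | 14.5 | 13.8 |
| gamma | 3.00 | 15.9 | 14.7 |
| gamma | 5.00 | 14.8 | 13.6 |

(each reading ± 1 percentage point)

- amount of target at 6.0 d, in percent of the substrate charged
- amount of side product at 6.0 d, in percent of the substrate charged

- solid reagent is a solid; its amount is given per volume of the solution
- candidate steps: open intermediate -> side product; solid reagent <-> coupling partner; substrate + coupling partner -> open intermediate; open intermediate -> target; open intermediate + capture agent -> trapped intermediate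
- at the start none of the solid reagent is in solution

That replacement needs a flat curve. Target in the gamma run reads 14.3% at 0.417 d and 14.8% at 5.00 d, with a scatter of 1 percentage point, and the alpha readings wander without a trend, so I treat both curves as level.

Now the run in slow motion. At the start no solid reagent is in solution, and the second portion of substrate follows after 1.0 min, far sooner than the first gamma reading, so I expect no mark of the dosing in the readings. The middle of the run, where the products form, lies before that reading, so these readings do not show it. They show the end: the mean target is 4.11 mM in alpha and 4.46 mM in gamma. The substrate charge grows by a factor of 2.31 between these runs, but the target grows by only 1.09. Both runs charge more substrate than solid reagent, so I take the solid reagent as the limiting reagent.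

Mean target per litre, averaged over both runs and divided by the solid reagent charged, gives the yield on solid reagent, w = 0.428. The same reckoning for side product gives v = 0.427. The remaining share, 0.145, is in neither product, and I expect it at the capture step.

For this flask, which also charges more substrate than solid reagent, I reckon 21.4% of target and 21.3% of side product. The forecast, on the ground that “These amounts barely depend on substrate”, says 21.6% and 21.3%, so its target stands 0.18 points above mine.

The flask gives 21.1% of target and 21.5% of side product, with 0% of solid reagent, 50.0% of substrate and 7.45% of trapped intermediate at 6.00 d. The w of this flask is 0.421.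

    open intermediate → side product (k = 0.0500 min⁻¹)
    solid reagent ⇌ coupling partner, rate k2*(cs2 - [coupling partner]) while solid is left; crystals form when [coupling partner] > cs2 (solubility = 7.60 mM, k = 0.720 min⁻¹)
    substrate + coupling partner → open intermediate (k = 14.5 M⁻¹ min⁻¹)
    open intermediate → target (k = 0.0490 min⁻¹)
    open intermediate + capture agent → trapped intermediate (k = 3.32 M⁻¹ min⁻¹)

A neighbour charged with 0.080 M of substrate keeps the solid reagent at 10.0 mM, so w and v give 5.35% of target and 5.34% of side product. That neighbour holds 0% of solid reagent at 6.00 d and gives 5.27% of target and 5.37% of side product.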